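## Analysis of the target

The target 21 is an unsymmetrical bis-coumarin with no stereocentre. Two 2H-chromen-2-one units are joined by one ether oxygen between C8 of the 7-methoxycoumarin (unprimed atoms, benzenoid ring A) and C8' of the 5',7'-dihydroxycoumarin (primed atoms, benzenoid ring B). Both ether carbons are flanked by two oxygen-bearing carbons: C8 lies between C7 (OMe) and C8a (O1), and C8' between C7' (OH) and C8a' (O1'). The diaryl ether is therefore tetra-ortho-substituted and electron-rich on both sides, which makes an Ullmann or SNAr coupling of two finished coumarins unattractive. The sensitive groups are the two lactones (opened by alkoxide or hydroxide, C3=C4 reducible by hydrogenation) and the free, oxidation-prone phenols of ring B. Three phenolic oxygens must be told apart, since O7 is methylated while O5' and O7' are free. The strategy rests on the C7–C8–C8a triad of ring A: three contiguous oxygenated carbons with the ether oxygen on the middle one make ring A a 2-aryloxyresorcinol, the aromatised form of a 2-aryloxycyclohexane-1,3-dione. That dione can be closed by a Claisen condensation that forms C8–C8a next to an ether oxygen already attached at an sp3 carbon, and the mirror symmetry of the resulting resorcinol removes any regiochemical question in the later pyranone annulation.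

## Retrosynthetic reasoning

**21 to 20 to 19.** The last operations touch only heteroatom bonds. The two free hydroxyls of ring B are traced back to benzyl ethers in 20, cleaved last by a Lewis acid so that neither C3=C4 bond meets hydrogen. Cutting O7–CH3 of 20 gives phenol 19, whose single free hydroxyl makes the methylation unambiguous.

**19 to 16 and 17.** The unprimed pyranone is cut at C4–C4a and O1–C2. This returns the 2-aryloxyresorcinol 16 and the three-carbon alkynoate 17. The cut is placed here because 16 has a mirror plane through C8 and the carbon para to it. The two carbons that are ortho to one hydroxyl and para to the other are equivalent, and whichever reacts, the neighbouring hydroxyl closes the lactone to the same 7-hydroxy-8-aryloxycoumarin. The forward reaction has to functionalise ring A and leave C6'–H of ring B alone.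

**16 to 15 to 14 (key disconnection).** Ring A of 16 is taken back to the enolised 5-silyloxy-1,3-dione 15 by restoring a silyloxy group on the carbon β to both carbonyls. The C8–C8a bond of 15 is then cut in a retro-Claisen sense, opening the ring to the δ-keto ester 14. C8 is chosen because it is the one carbon of the chain that is α to the ketone and also bears the aryloxy group, so its carbanion is the most stabilised, and its attack on the ester is the only closure that gives a six-membered ring. The gain is that the hindered diaryl ether oxygen now sits on a CH2 group. The forward step must close the ring before the silyloxy group is lost from the open chain.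

**14 to 8 and 13.** The bond between the ring-B oxygen O8' and the CH2 of the chain is cut, giving the 8-hydroxycoumarin 8 and the chloromethyl ketone 13. An SN2 reaction on an α-halo ketone is fast enough to tolerate the two ortho substituents around O8'.

**13 to 12 to 10 to 9.** The chloromethyl carbon of 13 is removed as a one-carbon diazo unit through diazoketone 12, leaving half ester 10. Compound 10 is the ring-opened form of the commercial anhydride 9, which already holds the five-carbon chain and its central silyloxy group.

**8 to 6 to 5 to 3 to 1 and 2.** The primed pyranone is cut at C3'=C4' and O1'–C2', an olefination–lactonisation in the forward sense, giving salicylaldehyde 6. Removing its formyl carbon gives catechol 5, in which only one unsubstituted carbon is ortho to a hydroxyl, so the forward formylation has one possible site. The second catechol oxygen, the future O8', is traced to the formyl group of 3 by an aryl-to-oxygen shift. Compound 3 is the dibenzyl ether of 1, made with 2. This order fixes the 5',7',8',8a' oxygen pattern without an electrophilic substitution of uncertain regiochemistry on a finished coumarin.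

## Alternatives that were turned down

**Alternative 1:** Ring A is cut at C4a–C8a and C5–C6 into a four-carbon ketene-acetal diene A2, carrying C6, C7 (OMe), C8 (OAr) and C8a, and the three-carbon ynal A3. In the forward direction a [4+2] cycloaddition, loss of the methoxy group from the acetal carbon and desilylation would give the salicylaldehyde A1. This route delivers ring A with the 7-methoxy group, the lactonising hydroxyl and the formyl carbon all in place, so it needs no late methylation and no C–H functionalisation of ring A. On that point it is stronger than the chosen route, and the later olefination to the pyranone is regiospecific. Against it, diene A2 carries four oxygen substituents and a doubly ortho-substituted aryloxy group on an internal carbon, which disfavours the s-cis conformation, and its ketene acetal is hydrolytically fragile. A3 is volatile and polymerises readily. Ring B must then be annulated late on a hydroxyl unveiled from a MOM ether, which requires the three-way differentiated phenol A4 at the outset and more protecting-group steps than the preparation of 8. The chosen strategy offers instead a stable δ-keto ester as precursor, ring B finished before the key step, and three steps from key-step product to target.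

**Alternative 2:** Here ring B, not ring A, is opened at C8'–C8a', leading back to the 3,5-dioxohexanoate A6, whose aryloxy group is the finished 7-methoxycoumarin. An alkoxide-mediated Claisen closure of the aryloxy-bearing carbanion onto the ester would give the 2-aryloxyphloroglucinol A5 directly. On paper this is the shortest plan and the best in protecting-group economy: no benzyl ethers, no final deprotection, no aromatisation step, and the methyl ether present from the start. In these respects it beats the chosen route. Two structural problems speak against it. First, 3,5-dioxo esters readily cyclise through oxygen to a 4-hydroxy-2-pyrone, here A7, in competition with C-acylation. Second, the pyranone of ring B must afterwards be annulated on A5, where the new C–C bond lies between two hydroxyls. Lactonisation through the hydroxyl next to the ether carbon gives 21, and through the other gives the 6-aryloxy isomer A8. Nothing in the substrate favours the first, more hindered one. The chosen strategy applies the same kind of closure to the ring whose product is a symmetrical resorcinol, so this ambiguity cannot arise, and it pays with two benzyl ethers and a methylation.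

**Alternative 3:** Ring A is cut at C4a–C5, giving the 4-aryloxy-3,5-dioxohept-6-enoate A10 with a β-methoxyenone terminus. A chelating magnesium alkoxide base would make C2 add to the enone terminus, and loss of methoxide and aromatisation would give the benzoate A9. This product has a carbon substituent on the future C4a and two ring-A hydroxyls that differ chemically, one being hydrogen-bonded to the ester. O7 methylation is therefore selective and no arene C–H functionalisation is needed, which is an advantage over the chosen route. The drawbacks are the wrong oxidation level of the ester, which must be brought to the aldehyde before the pyranone can be built, and the nature of A10. It is a 2-aryloxy-1,3-diketone between a β-keto ester and a vinylogous ester: highly enolised, liable to retro-Claisen cleavage and to O-cyclisation, and it has to be assembled by acylation at or next to a hindered aryloxy-bearing carbon. It also needs the differentiated phenol A4 and a late annulation of ring B. At least six steps follow the key step, against three in the chosen route, and the precursor is far denser in reactive functionality than 14.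

Key step: step 9

Assumption: compounds 10 to 15 are racemic, since their single stereocentre (C3 of the hexanoate chain) becomes an aromatic carbon in step 9 and its configuration is immaterial.

## Route

Step 1
Reactants: 1 2,4,6-trihydroxybenzaldehyde; 2 benzyl bromide
Product: 3 2,4-bis(benzyloxy)-6-hydroxybenzaldehyde
Conditions: BnBr (2.05 equiv), K2CO3 (2.1 equiv), DMF, 0 °C to rt
Reagents that add atoms: benzyl bromide (2), BrCc1ccccc1
Why: Williamson etherification; the para hydroxyl and one ortho hydroxyl of 1 are alkylated, while the last ortho hydroxyl is held in a six-membered hydrogen bond to the formyl oxygen and is too weakly nucleophilic to react when two equivalents of 2 are used.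

Step 2
Reactants: 3 2,4-bis(benzyloxy)-6-hydroxybenzaldehyde
Product: 5 3,5-bis(benzyloxy)benzene-1,2-diol, via 2,4-bis(benzyloxy)-6-hydroxyphenyl formate 4 (not isolated)
Conditions: 30% aq. H2O2 (1.2 equiv), NaOH (1.1 equiv), THF/H2O, 0 °C, Ar; then 1 M HCl
Reagents that add atoms: hydrogen peroxide, OO
Why: Dakin oxidation; hydroperoxide adds to the formyl group and the electron-rich aryl ring migrates to oxygen (Baeyer–Villiger-type shift) to give formate 4, which is saponified in the flask. Low temperature, inert gas and an acidic quench should keep the electron-rich catechol from further oxidation, and crude 5 is best used at once.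

Step 3
Reactants: 5 3,5-bis(benzyloxy)benzene-1,2-diol
Product: 6 4,6-bis(benzyloxy)-2,3-dihydroxybenzaldehyde
Conditions: MgCl2 (3 equiv), Et3N (6 equiv), (CH2O)n (8 equiv), MeCN, reflux, Ar; then 1 M HCl
Reagents that add atoms: formaldehyde (as paraformaldehyde), C=O
Why: Magnesium-mediated ortho-formylation of a phenol (Casnati–Skattebøl type); the magnesium phenoxide delivers formaldehyde through a six-membered transition state to the ortho carbon and the benzylic alkoxide is oxidised by hydride transfer to a second formaldehyde. In 5 only one ring carbon is both unsubstituted and ortho to a hydroxyl, so the formyl group can enter only there.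

Step 4
Reactants: 6 4,6-bis(benzyloxy)-2,3-dihydroxybenzaldehyde
Product: 8 5,7-bis(benzyloxy)-8-hydroxy-2H-chromen-2-one, via ethyl (E)-3-[4,6-bis(benzyloxy)-2,3-dihydroxyphenyl]prop-2-enoate 7 (not isolated)
Conditions: Ph3P=CHCO2Et (1.3 equiv), PhNEt2, 210 °C, Ar
Reagents that add atoms: ethyl (triphenylphosphoranylidene)acetate, CCOC(=O)C=P(c1ccccc1)(c1ccccc1)c1ccccc1
Why: Wittig olefination with a stabilised ylide gives E-cinnamate 7; at 210 °C the double bond isomerises and the 2-hydroxyl lactonises with loss of ethanol (thermal Wittig–lactonisation route to coumarins). The 3-hydroxyl cannot reach the ester and remains as the 8-hydroxyl of 8.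

Step 5
Reactants: 9 3-[(tert-butyldimethylsilyl)oxy]glutaric anhydride (4-[(tert-butyldimethylsilyl)oxy]oxane-2,6-dione)
Product: 10 rac-3-[(tert-butyldimethylsilyl)oxy]-5-methoxy-5-oxopentanoic acid
Conditions: MeOH (5 equiv), DMAP (0.05 equiv), CH2Cl2, rt
Reagents that add atoms: methanol, CO
Why: Nucleophilic ring opening of a cyclic anhydride by an alcohol under DMAP catalysis; the achiral anhydride gives the racemic half ester, which is acceptable because this stereocentre is erased in step 9.

Step 6
Reactants: 10 rac-3-[(tert-butyldimethylsilyl)oxy]-5-methoxy-5-oxopentanoic acid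
Product: 12 rac-methyl 3-[(tert-butyldimethylsilyl)oxy]-6-diazo-5-oxohexanoate, via isobutyl carbonic mixed anhydride 11 (not isolated)
Conditions: i-BuOCOCl (1.05 equiv), N-methylmorpholine (1.05 equiv), THF, −15 °C; then CH2N2 (2.5 equiv), Et2O, 0 °C
Reagents that add atoms: diazomethane, C=[N+]=[N-]; isobutyl chloroformate, CC(C)COC(Cl)=O (its atoms stay only in intermediate 11)
Why: Activation of the acid as a mixed carbonic anhydride and C-acylation of diazomethane (first stage of an Arndt–Eistert sequence); the conditions are non-acidic and leave the silyl ether and the methyl ester untouched.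

Step 7
Reactants: 12 rac-methyl 3-[(tert-butyldimethylsilyl)oxy]-6-diazo-5-oxohexanoate
Product: 13 rac-methyl 3-[(tert-butyldimethylsilyl)oxy]-6-chloro-5-oxohexanoate
Conditions: HCl (4 M in dioxane, 1.05 equiv), Et2O, −20 to 0 °C
Reagents that add atoms: hydrogen chloride, Cl
Why: C-protonation of the diazoketone and SN2 displacement of dinitrogen by chloride give the chloromethyl ketone; one equivalent of anhydrous HCl at low temperature is consumed by the diazo group faster than it can cleave the secondary TBS ether.

Step 8
Reactants: 8 5,7-bis(benzyloxy)-8-hydroxy-2H-chromen-2-one; 13 rac-methyl 3-[(tert-butyldimethylsilyl)oxy]-6-chloro-5-oxohexanoate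
Product: 14 rac-methyl 6-{[5,7-bis(benzyloxy)-2-oxo-2H-chromen-8-yl]oxy}-3-[(tert-butyldimethylsilyl)oxy]-5-oxohexanoate
Conditions: K2CO3 (1.5 equiv), KI (0.1 equiv), acetone, rt
Reagents that add atoms: none
Why: Williamson ether synthesis on an α-halo ketone, among the most reactive SN2 electrophiles and further activated as the iodide by KI, so that even the doubly ortho-substituted phenoxide of 8 should be alkylated at rt with a base too weak to enolise the ketone appreciably. The future diaryl ether oxygen is thereby bonded to an sp3 carbon.

Step 9
Reactants: 14 rac-methyl 6-{[5,7-bis(benzyloxy)-2-oxo-2H-chromen-8-yl]oxy}-3-[(tert-butyldimethylsilyl)oxy]-5-oxohexanoate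
Product: 16 5,7-bis(benzyloxy)-8-(2,6-dihydroxyphenoxy)-2H-chromen-2-one, via 2-aryloxy-3-hydroxy-5-silyloxycyclohex-2-en-1-one 15 (not isolated)
Conditions: NaH (2.5 equiv), MeOH (0.1 equiv), THF, 0 °C to rt; then 2 M HCl, THF, 50 °C
Reagents that add atoms: none
Why: Dieckmann-type (intramolecular Claisen) condensation followed by eliminative aromatisation: under NaH with a trace of methoxide the ketone of 14 is enolised reversibly, and the enolate at C6, the most acidic position because the aryloxy group adds its inductive pull to that of the ketone, attacks the ester carbonyl C1 and expels methoxide, forming C6–C1, the future C8–C8a bond of ring A. The ring closes in a 6-(enolendo)-exo-trig mode, and attack from C4 or C2 would need a four-membered ring, so C6 is the only productive nucleophile. The 2-aryloxy-1,3-dione is far more acidic than anything else present and is held as its delocalised sodium enolate (15 after protonation), which makes the closure irreversible. On acidification the silyloxy group, now on a ring carbon β to both carbonyls, is lost as silanol (or as water after desilylation) through enolisation towards the adjacent CH2, and the resulting cyclohexadienone tautomerises to resorcinol 16 with aromaticity as driving force. The closest known reactions are the base-mediated cyclisation of 5-oxohexanoates to cyclohexane-1,3-diones and the acid dehydration of 5-hydroxycyclohexane-1,3-dione to resorcinol. No stereocentre is formed and the one in 14 disappears. The selectivity needed is ring closure ahead of E1cB loss of silanolate from the C4 or C2 enolates of the open chain, and the higher acidity of C6–H, the poor leaving-group ability of the hindered silanolate and the speed of six-ring closure onto a methyl ester should secure it. Should methoxide open the ring-B lactone, the Z-hydroxycinnamate relactonises in the acid stage, and the benzyl ethers are inert to both stages.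

Step 10
Reactants: 16 5,7-bis(benzyloxy)-8-(2,6-dihydroxyphenoxy)-2H-chromen-2-one; 17 ethyl propiolate
Product: 19 5,7-bis(benzyloxy)-8-[(7-hydroxy-2-oxo-2H-chromen-8-yl)oxy]-2H-chromen-2-one, via ethyl (Z)-3-(3-aryloxy-2,4-dihydroxyphenyl)prop-2-enoate 18 (not isolated)
Conditions: 17 (2 equiv), Pd(OAc)2 (3 mol%), CF3CO2H/CH2Cl2 (1:3), rt
Reagents that add atoms: ethyl propiolate (17), C#CC(=O)OCC
Why: Palladium-catalysed hydroarylation of an alkynoate by an electron-rich phenol followed by lactonisation (Fujiwara–Kitamura/Trost-type coumarin synthesis): the alkyne coordinated to divalent palladium is attacked by the ring-A carbon para to one hydroxyl and ortho to the other, protodemetalation gives Z-cinnamate 18, and the neighbouring hydroxyl closes the lactone with loss of ethanol. The two reactive positions of 16 are equivalent by symmetry, and ring B, which has no free hydroxyl, a C6' flanked by two benzyloxy groups and a conjugated lactone, should be much less reactive.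

Step 11
Reactants: 19 5,7-bis(benzyloxy)-8-[(7-hydroxy-2-oxo-2H-chromen-8-yl)oxy]-2H-chromen-2-one
Product: 20 5,7-bis(benzyloxy)-8-[(7-methoxy-2-oxo-2H-chromen-8-yl)oxy]-2H-chromen-2-one
Conditions: MeI (3 equiv), K2CO3 (2 equiv), acetone, 50 °C
Reagents that add atoms: iodomethane, CI
Why: Williamson O-methylation of the only free phenol; carbonate in acetone does not open the coumarin lactones.

Step 12
Reactants: 20 5,7-bis(benzyloxy)-8-[(7-methoxy-2-oxo-2H-chromen-8-yl)oxy]-2H-chromen-2-one
Product: 21 5,7-dihydroxy-8-[(7-methoxy-2-oxo-2H-chromen-8-yl)oxy]-2H-chromen-2-one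
Conditions: BCl3 (1 M in CH2Cl2, 5 equiv), C6HMe5 (6 equiv), CH2Cl2, −78 °C; then H2O
Reagents that add atoms: none
Why: Lewis-acid debenzylation with a cation scavenger: BCl3 ionises the benzyl ethers and pentamethylbenzene traps the benzyl cation by Friedel–Crafts alkylation, so the phenol rings are not C-benzylated. At −78 °C the aryl methyl ether, the diaryl ether and both lactones should survive, and the C3=C4 double bonds are never exposed to hydrogenation.

## Compound list

1 | 2,4,6-trihydroxybenzaldehyde | O=Cc1c(O)cc(O)cc1O | starting material
2 | benzyl bromide | BrCc1ccccc1 | starting material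
3 | 2,4-bis(benzyloxy)-6-hydroxybenzaldehyde | O=Cc1c(O)cc(OCc2ccccc2)cc1OCc1ccccc1 | intermediate
4 | 2,4-bis(benzyloxy)-6-hydroxyphenyl formate | O=COc1c(O)cc(OCc2ccccc2)cc1OCc1ccccc1 | intermediate (not isolated)
5 | 3,5-bis(benzyloxy)benzene-1,2-diol | Oc1cc(OCc2ccccc2)cc(OCc2ccccc2)c1O | intermediate
6 | 4,6-bis(benzyloxy)-2,3-dihydroxybenzaldehyde | O=Cc1c(O)c(O)c(OCc2ccccc2)cc1OCc1ccccc1 | intermediate
7 | ethyl (E)-3-[4,6-bis(benzyloxy)-2,3-dihydroxyphenyl]prop-2-enoate | CCOC(=O)/C=C/c1c(O)c(O)c(OCc2ccccc2)cc1OCc1ccccc1 | intermediate (not isolated)
8 | 5,7-bis(benzyloxy)-8-hydroxy-2H-chromen-2-one | O=c1ccc2c(OCc3ccccc3)cc(OCc3ccccc3)c(O)c2o1 | intermediate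
9 | 3-[(tert-butyldimethylsilyl)oxy]glutaric anhydride | CC(C)(C)[Si](C)(C)OC1CC(=O)OC(=O)C1 | starting material
10 | rac-3-[(tert-butyldimethylsilyl)oxy]-5-methoxy-5-oxopentanoic acid | COC(=O)CC(O[Si](C)(C)C(C)(C)C)CC(=O)O | intermediate
11 | rac-3-[(tert-butyldimethylsilyl)oxy]-5-methoxy-5-oxopentanoic isobutyl carbonic anhydride | COC(=O)CC(O[Si](C)(C)C(C)(C)C)CC(=O)OC(=O)OCC(C)C | intermediate (not isolated)
12 | rac-methyl 3-[(tert-butyldimethylsilyl)oxy]-6-diazo-5-oxohexanoate | COC(=O)CC(O[Si](C)(C)C(C)(C)C)CC(=O)C=[N+]=[N-] | intermediate
13 | rac-methyl 3-[(tert-butyldimethylsilyl)oxy]-6-chloro-5-oxohexanoate | COC(=O)CC(O[Si](C)(C)C(C)(C)C)CC(=O)CCl | intermediate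
14 | rac-methyl 6-{[5,7-bis(benzyloxy)-2-oxo-2H-chromen-8-yl]oxy}-3-[(tert-butyldimethylsilyl)oxy]-5-oxohexanoate | COC(=O)CC(O[Si](C)(C)C(C)(C)C)CC(=O)COc1c(OCc2ccccc2)cc(OCc2ccccc2)c2ccc(=O)oc12 | intermediate
15 | rac-2-{[5,7-bis(benzyloxy)-2-oxo-2H-chromen-8-yl]oxy}-5-[(tert-butyldimethylsilyl)oxy]-3-hydroxycyclohex-2-en-1-one (enol form of the 1,3-dione) | O=C1CC(O[Si](C)(C)C(C)(C)C)CC(O)=C1Oc1c(OCc2ccccc2)cc(OCc2ccccc2)c2ccc(=O)oc12 | intermediate (not isolated)
16 | 5,7-bis(benzyloxy)-8-(2,6-dihydroxyphenoxy)-2H-chromen-2-one | Oc1cccc(O)c1Oc1c(OCc2ccccc2)cc(OCc2ccccc2)c2ccc(=O)oc12 | intermediate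
17 | ethyl propiolate | C#CC(=O)OCC | starting material
18 | ethyl (Z)-3-(3-{[5,7-bis(benzyloxy)-2-oxo-2H-chromen-8-yl]oxy}-2,4-dihydroxyphenyl)prop-2-enoate | CCOC(=O)/C=C\c1ccc(O)c(Oc2c(OCc3ccccc3)cc(OCc3ccccc3)c3ccc(=O)oc23)c1O | intermediate (not isolated)
19 | 5,7-bis(benzyloxy)-8-[(7-hydroxy-2-oxo-2H-chromen-8-yl)oxy]-2H-chromen-2-one | O=c1ccc2ccc(O)c(Oc3c(OCc4ccccc4)cc(OCc4ccccc4)c4ccc(=O)oc34)c2o1 | intermediate
20 | 5,7-bis(benzyloxy)-8-[(7-methoxy-2-oxo-2H-chromen-8-yl)oxy]-2H-chromen-2-one | COc1ccc2ccc(=O)oc2c1Oc1c(OCc2ccccc2)cc(OCc2ccccc2)c2ccc(=O)oc12 | intermediate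
21 | 5,7-dihydroxy-8-[(7-methoxy-2-oxo-2H-chromen-8-yl)oxy]-2H-chromen-2-one | COc1ccc2ccc(=O)oc2c1Oc1c(O)cc(O)c2ccc(=O)oc12 | target

## Step count and least certain steps

Total step count: 12. Longest linear sequence: 9 steps (steps 1 to 4 and 8 to 12). The second branch (steps 5 to 7) joins at step 8.

**Step 9 (key step).** The most likely failure is E1cB loss of the silyloxy group from the open chain through the C4 or C2 enolate before the ring closes. This would leave an acyclic E-enone whose ends cannot meet. Opening of the ring-B lactone by methoxide is a lesser concern because it reverses on acidification. The fallback takes the leaving group out of the chain and aromatises by oxidation instead of elimination. It sets out from 8 and rejoins the route at 16: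
- Commercial methyl 5-chloro-5-oxopentanoate is converted with CH2N2 into methyl 6-diazo-5-oxohexanoate F1 and then with HCl into methyl 6-chloro-5-oxohexanoate F2.
- F2 alkylates 8 (K2CO3, KI, acetone) to methyl 6-{[5,7-bis(benzyloxy)-2-oxo-2H-chromen-8-yl]oxy}-5-oxohexanoate F3.
- NaH in THF closes F3, which has no β-leaving group, to 2-{[5,7-bis(benzyloxy)-2-oxo-2H-chromen-8-yl]oxy}cyclohexane-1,3-dione F4.
- Dehydrogenation of F4 (DDQ, dioxane, reflux; or Pd(O2CCF3)2 with O2 in DMSO) should give 16.

**Step 8.** Carbonate may induce loss of silanolate from the β-silyloxy ketone in 13 or 14, and slow O-alkylation of the doubly ortho-substituted phenoxide would let self-condensation of 13 compete. The fallback is a neutral carbenoid O–H insertion. It sets out from diazoketone 12 and phenol 8, which with Rh2(OAc)4 (1 mol%) in CH2Cl2 at rt should give 14 directly, where the route is rejoined. Step 7 is omitted and no new compound is made (F0).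

**Step 10.** Hydroarylation could also occur at C6'–H of ring B, a second annulation could take place on the remaining hydroxyl side of ring A, or the benzyl ethers could be eroded by acid. The fallback installs the carbon ortho to a free hydroxyl, which only ring A has. It sets out from 16 and rejoins at 19:
- Magnesium-mediated ortho-formylation (MgCl2, Et3N, paraformaldehyde, MeCN, reflux) should give 3-{[5,7-bis(benzyloxy)-2-oxo-2H-chromen-8-yl]oxy}-2,4-dihydroxybenzaldehyde F5.
- Wittig olefination with Ph3P=CHCO2Et in PhNEt2 gives ethyl (E)-3-(3-{[5,7-bis(benzyloxy)-2-oxo-2H-chromen-8-yl]oxy}-2,4-dihydroxyphenyl)prop-2-enoate F6.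
- F6 isomerises and lactonises at 210 °C to 19.

**Step 3 (with step 2).** The electron-rich catechol 5 may be degraded oxidatively during its formation or handling, and its chelated magnesium catecholate may react sluggishly with formaldehyde. The fallback avoids any free catechol by building the pyranone first and introducing O8' afterwards. It sets out from 3 and rejoins at 8:
- Wittig olefination of 3 gives ethyl (E)-3-[2,4-bis(benzyloxy)-6-hydroxyphenyl]prop-2-enoate F7, which lactonises at 210 °C in PhNEt2 to 5,7-bis(benzyloxy)-2H-chromen-2-one F8.
- Vilsmeier formylation (POCl3, DMF) should give 5,7-bis(benzyloxy)-2-oxo-2H-chromene-8-carbaldehyde F9.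
- Baeyer–Villiger oxidation with mCPBA gives 5,7-bis(benzyloxy)-2-oxo-2H-chromen-8-yl formate F10.
- Mild methanolysis (catalytic K2CO3, MeOH) releases 8.

The weak point of this fallback is the site of formylation, C8 against C6, which is why it is not the main route.

## Further compounds

F1 | step 9 | methyl 6-diazo-5-oxohexanoate | COC(=O)CCCC(=O)C=[N+]=[N-]
F2 | step 9 | methyl 6-chloro-5-oxohexanoate | COC(=O)CCCC(=O)CCl
F3 | step 9 | methyl 6-{[5,7-bis(benzyloxy)-2-oxo-2H-chromen-8-yl]oxy}-5-oxohexanoate | COC(=O)CCCC(=O)COc1c(OCc2ccccc2)cc(OCc2ccccc2)c2ccc(=O)oc12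
F4 | step 9 | 2-{[5,7-bis(benzyloxy)-2-oxo-2H-chromen-8-yl]oxy}cyclohexane-1,3-dione | O=C1CCCC(=O)C1Oc1c(OCc2ccccc2)cc(OCc2ccccc2)c2ccc(=O)oc12
F0 | step 8 | none | none
F5 | step 10 | 3-{[5,7-bis(benzyloxy)-2-oxo-2H-chromen-8-yl]oxy}-2,4-dihydroxybenzaldehyde | O=Cc1ccc(O)c(Oc2c(OCc3ccccc3)cc(OCc3ccccc3)c3ccc(=O)oc23)c1O
F6 | step 10 | ethyl (E)-3-(3-{[5,7-bis(benzyloxy)-2-oxo-2H-chromen-8-yl]oxy}-2,4-dihydroxyphenyl)prop-2-enoate | CCOC(=O)/C=C/c1ccc(O)c(Oc2c(OCc3ccccc3)cc(OCc3ccccc3)c3ccc(=O)oc23)c1O
F7 | step 3 | ethyl (E)-3-[2,4-bis(benzyloxy)-6-hydroxyphenyl]prop-2-enoate | CCOC(=O)/C=C/c1c(O)cc(OCc2ccccc2)cc1OCc1ccccc1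
F8 | step 3 | 5,7-bis(benzyloxy)-2H-chromen-2-one | O=c1ccc2c(OCc3ccccc3)cc(OCc3ccccc3)cc2o1
F9 | step 3 | 5,7-bis(benzyloxy)-2-oxo-2H-chromene-8-carbaldehyde | O=Cc1c(OCc2ccccc2)cc(OCc2ccccc2)c2ccc(=O)oc12
F10 | step 3 | 5,7-bis(benzyloxy)-2-oxo-2H-chromen-8-yl formate | O=COc1c(OCc2ccccc2)cc(OCc2ccccc2)c2ccc(=O)oc12
A1 | alternative 1 | 3-[2,4-bis(benzyloxy)-6-(methoxymethoxy)phenoxy]-2-hydroxy-4-methoxybenzaldehyde | COc1ccc(C=O)c(O)c1Oc1c(OCOC)cc(OCc2ccccc2)cc1OCc1ccccc1
A2 | alternative 1 | 2-[2,4-bis(benzyloxy)-6-(methoxymethoxy)phenoxy]-1,3-dimethoxy-1-(trimethylsilyloxy)buta-1,3-diene | C=C(OC)C(Oc1c(OCOC)cc(OCc2ccccc2)cc1OCc1ccccc1)=C(OC)O[Si](C)(C)C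
A3 | alternative 1 | propynal | C#CC=O
A4 | alternative 1 | 2,4-bis(benzyloxy)-6-(methoxymethoxy)phenol | COCOc1cc(OCc2ccccc2)cc(OCc2ccccc2)c1O
A5 | alternative 2 | 7-methoxy-8-(2,4,6-trihydroxyphenoxy)-2H-chromen-2-one | COc1ccc2ccc(=O)oc2c1Oc1c(O)cc(O)cc1O
A6 | alternative 2 | methyl 6-[(7-methoxy-2-oxo-2H-chromen-8-yl)oxy]-3,5-dioxohexanoate | COC(=O)CC(=O)CC(=O)COc1c(OC)ccc2ccc(=O)oc12
A7 | alternative 2 | 4-hydroxy-6-{[(7-methoxy-2-oxo-2H-chromen-8-yl)oxy]methyl}-2H-pyran-2-one | COc1ccc2ccc(=O)oc2c1OCc1cc(O)cc(=O)o1
A8 | alternative 2 | 5,7-dihydroxy-6-[(7-methoxy-2-oxo-2H-chromen-8-yl)oxy]-2H-chromen-2-one | COc1ccc2ccc(=O)oc2c1Oc1c(O)cc2oc(=O)ccc2c1O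
A9 | alternative 3 | methyl 3-[2,4-bis(benzyloxy)-6-(methoxymethoxy)phenoxy]-2,4-dihydroxybenzoate | COC(=O)c1ccc(O)c(Oc2c(OCOC)cc(OCc3ccccc3)cc2OCc2ccccc2)c1O
A10 | alternative 3 | methyl (E)-4-[2,4-bis(benzyloxy)-6-(methoxymethoxy)phenoxy]-7-methoxy-3,5-dioxohept-6-enoate (racemic, largely enolised) | CO/C=C/C(=O)C(Oc1c(OCOC)cc(OCc2ccccc2)cc1OCc1ccccc1)C(=O)CC(=O)OC
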